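The numbers were drawn at random within sensible limits.

Start from the constants: set the ring-closing one against the two that build dimers, and they tell where G.Z goes.

    G + Z → G.Z (k1 = 0.21 L mol⁻¹ min⁻¹)
    G.Z → Q (k2 = 0.032 min⁻¹)
    G + G.Z → G.G.Z (k3 = 0.056 L mol⁻¹ min⁻¹)
    2 Z → Z2 (k4 = 0.29 L mol⁻¹ min⁻¹)
    G + G.Z → J (k5 = 0.087 L mol⁻¹ min⁻¹)
    Z → E (k6 = 0.045 min⁻¹)

G 0.46 M; Z 0.598 M; time 40 h

- which holds at 40 h: what has brought the reaction to rest, or that it has not come to rest (it is still moving / Z has run out first / all of G has reacted)
- the Q standing at 40 h, as a percentage of the G charged
- the J standing at 40 h, as a percentage of the G charged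
- the G.G.Z standing at 40 h, as a percentage of the G charged

- a species is counted by the G in it: one G.G.Z or J counts as two
- two of one species on the left: rate k times its square, two consumed each time
- the reaction counts as stopped when no species that holds the G changes by six tenths of a point or more over the second half of the time
- run time (flask): 40 h

Form the crossing concentration, the [G] at which G.Z closes to Q as fast as it takes on a further G: 0.224 M, the effective molarity of this ring. Of each G.Z, the share crossing/(crossing + [G]) becomes Q; the rest becomes J or G.G.Z and takes a further G along.

Turn the time first. Decay alone gives Z a life of 22.2 min and ring closure alone gives G.Z 31.2 min, far shorter than 40 h, so expect a longer run to change nothing.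

Turn [Z] next. At the start the step to G.Z uses Z at 0.28 of the rate at which dimerisation uses it, so expect extra Z to buy G.Z slowly, roughly as a logarithm of its charge.

Turn [G] last, and replace its falling curve by a mean, 0.7 of the charge: 0.322 M. Integrating the loss of Z at that mean makes 0.164 M of G.Z. The mean stands above the crossing, and the share to Q comes to 41.0 %. Commit to Q 14.6 %, J 25.6 % and G.G.Z 16.5 %. Check the mean: [G] ends at 0.199 M, so the straight mean is 0.330 M, close to the one assumed. This shows that the reckoning agrees with itself, not that it agrees with the flask.

The forecast says Z has run out first, with Q 17.4 %, J 24.9 % and G.G.Z 16 %, holding that “Z disappears within about 30 minutes”. Its Q stands above mine.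

The flask gives Z has run out first, with Q 17.7 %, J 24.8 % and G.G.Z 16.0 %. Z is the limiting reagent, 0 % of it left at 40.0 h, and Q still stands at 17.7 % after 400 h. Use the crossing once more: Q against the dimers puts the mean [G] that G.Z met at 0.257 M, lower than my mean. That gap is the error of the mean, and my Q stands 3.1 percentage points below the flask's.

Carry it to the neighbour charged with 1.2 M of G: a mean of 0.840 M makes 0.287 M of G.Z and sends 21.0 % of it to Q, so Q comes to 5.02 %. That flask gives 5.71 %.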